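The question is what share of the converted L stands as J in each set-up, and whether the lead clears the margin.

| flask | L | Q | time | remark |
|---|---|---|---|---|
| Tuesday's | 1.6 M | 0.1 mol% | 8.0 h | everything together in a closed stirred flask, run for 8.0 h |
| Monday's | 1.6 M (fed, over 4.00 h) | 0.1 mol% | 8.0 h | a stirred flask in which L is dosed at a steady rate over 4.00 h without added volume, worked up at 8.0 h |
| Wednesday's | 1.6 M | 0.1 mol% | 8.0 h | a tube with plug flow, the mixed feed as stated, residence time 8.0 h |
| Thursday's | 1.6 M | 0.1 mol% |  | one stirred flow tank at steady state, fed with the mixture as stated, mean residence time 8.0 h |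

    G + Q ⇌ Z + Q, rate k1*[Q]*[G] forward; the back reaction follows from the equilibrium constant (K1 = 1.8, k1 = 26 M⁻¹ h⁻¹)
    Z + Q ⇌ L + Q, rate k2*[Q]*[Z] forward; the back reaction follows from the equilibrium constant (k2 = 42 M⁻¹ h⁻¹)
    J + Q ⇌ G + Q, rate k3*[Q]*[J] forward; the back reaction follows from the equilibrium constant (K3 = 1.5, k3 = 150 M⁻¹ h⁻¹)
    L ⇌ J (K4 = 1.4, k4 = 0.099 h⁻¹)

* the set-up with the highest share of J in all that became J or G or Z, at the outlet or at the end ("none" if the first two lie within 2 percentage points) (Tuesday's / Monday's / Wednesday's / Thursday's / none)
* share of J in all that became J or G or Z, at the outlet or at the end, Tuesday's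
* share of J in all that became J or G or Z, at the outlet or at the end, Monday's
* share of J in all that became J or G or Z, at the outlet or at the end, Wednesday's
* share of J in all that became J or G or Z, at the outlet or at the end, Thursday's

- the stated concentrations are those of everything mixed, before any reaction; amounts are the same in each set-up
- the feed brings no volume worth counting
- run time (Tuesday's): 8.0 h

Q stays at one concentration, so each catalysed step is pseudo-first-order. L leaves by two doors: uncatalysed to J, and catalysed to Z, the reverse of the second step.

[Q] = 0.00160 M
L to Z: 0.254 h⁻¹
L to J: 0.099 h⁻¹
opening: 28.0%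

This is the opening share: the fraction of departing L that enters J directly, which is where the share curve starts in Tuesday's flask.

The level comes from the equilibrium constants, and the first slope from J's exit set against the products' return to L:

level: 19.2%
J's exit: 0.311 h⁻¹
return: 0.0682 h⁻¹
slope: 0.0340 h⁻¹, falling
straight line meets the level at 2.59 h

The curve does not stop there. J passes to G with a half-life of 2.9 h by the forward step alone, and G passes on with 17 h, a slower hand-over. So a knee is due near 2.9 h, when J and G begin to share the opening inflow:

dip: 11.2%

This lies under the level, so the curve crosses the level, sinks towards the dip and climbs back slowly. The reckoning places Tuesday's 8.0 h reading between the two. Wednesday's tube is Tuesday's flask with length for time and reads the same. Monday's dosed material is 4.00 h to 8.0 h old, younger than Tuesday's, and Thursday's tank mixes in ages below 2.59 h, so both should stand higher.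

The forecast gives 16.3%, 17.1%, 16.3% and 18.2% for Tuesday's, Monday's, Wednesday's and Thursday's and calls none, on the ground: “it leads the dosed run by only about 1 point, inside the 2-point margin”.

The flasks read 16.3% for Tuesday's, 16.3% for Wednesday's, 17.2% for Monday's and 18.2% for Thursday's, so the call is none, with a lead of 1.00 percentage point under the margin. Wednesday's tube, left until 80.0 h, reads 19.2%. A tube like Wednesday's charged at 0.40 M with the same loading holds 4.00 × 10⁻⁴ M of Q, a quarter of Wednesday's [Q], so its opening share is 60.9% against 28.0%, and at 8.0 h it reads 43.2%.

The constants used here were drawn at random within sensible limits; the result is computed.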